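## Retrosynthetic overview

1. The target acid comes from its tert-butyl ester by acid cleavage in the last step.
2. Both rings form together: oxidation of an acyclic (4R,6R)-tetraenol gives a ketone-tethered tetraene that closes the cyclohexene and the cyclopentanone in one intramolecular Diels–Alder step (bonds C4–C5 and C3a–C7a). No ring exists before this step.
3. The tetraenol comes from an internal alkyne by syn-hydrozirconation and Negishi coupling with a dienyl iodide (C8–C9 bond, all-E triene).
4. The alkynol comes from a Marshall propargylation of an α-methyl-β,γ-unsaturated aldehyde with the allenylindium from (S)-hex-3-yn-2-yl mesylate (sets C6; the C5 carbinol is erased later).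
5. The aldehyde comes from asymmetric hydroformylation of a dienoate made from acrolein (sets C4); the dienyl iodide comes from ethylcupration and iodination of a styrylacetylene.

Assumption: the ligand enantiomers named in steps 2 and 3 are taken to give the (4R)-aldehyde and the (2S)-alcohol; if either sense is the reverse, the mirror-image ligand is used.

## Route

Step 1
Reactants: 1 tert-butyl 2-bromobutanoate (racemic); 2 triphenylphosphine; 3 acrolein
Product: 6 tert-butyl (2E)-2-ethylpenta-2,4-dienoate, via phosphonium bromide 4 (not isolated), via phosphorus ylide 5 (not isolated)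
Conditions: PPh3, PhMe, 90 °C; then aq. NaOH, CH2Cl2, rt; then 3, CH2Cl2, 0 °C to rt
Reagents that add atoms: none
Why: SN2 quaternisation and deprotonation give the ester-stabilised ylide, whose Wittig reaction with the unhindered aldehyde of acrolein gives the (2E)-trisubstituted dienoate; no stereocentre is formed.

Step 2
Reactants: 6 tert-butyl (2E)-2-ethylpenta-2,4-dienoate
Product: 7 tert-butyl (2E,4R)-2-ethyl-4-methyl-5-oxopent-2-enoate
Conditions: Rh(acac)(CO)2 (0.5 mol%), (S,S,S)-BisDiazaphos (0.6 mol%), CO/H2 (1:1, 10 bar), THF, 40 °C; crude solution used at once in step 5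
Reagents that add atoms: carbon monoxide [C-]#[O+]
Why: Rhodium-catalysed asymmetric hydroformylation of a 1,3-diene: Rh–H adds to the terminal CH2, the resulting η3-allyl is acylated at the internal carbon so the trisubstituted alkene stays conjugated with the ester, and the chiral bis(diazaphospholane) ligand selects the alkene face to set C4 as (R).

Step 3
Reactants: 8 hex-3-yn-2-one
Product: 9 (2S)-hex-3-yn-2-ol
Conditions: RuCl[(S,S)-TsDPEN](p-cymene) (0.5 mol%), i-PrOH, rt
Reagents that add atoms: none
Why: Noyori asymmetric transfer hydrogenation of an alkynyl ketone, in which the alkyne takes the place of the aryl group in the Ru–H/N–H transition state so that the (S,S) catalyst gives the (S)-propargylic alcohol.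

Step 4
Reactants: 9 (2S)-hex-3-yn-2-ol
Product: 10 (2S)-hex-3-yn-2-yl methanesulfonate
Conditions: MsCl, Et3N, CH2Cl2, −78 °C
Reagents that add atoms: methanesulfonyl chloride CS(=O)(=O)Cl
Why: O-sulfonylation of the alcohol leaves the C–O bond untouched, so C2 stays (S).

Step 5
Reactants: 7 tert-butyl (2E,4R)-2-ethyl-4-methyl-5-oxopent-2-enoate; 10 (2S)-hex-3-yn-2-yl methanesulfonate
Product: 12 tert-butyl (2E,4R,5S,6R)-2-ethyl-5-hydroxy-4,6-dimethyldec-2-en-7-ynoate, via allenylindium reagent 11 (not isolated)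
Conditions: Pd(dppf)Cl2 (5 mol%), InI (1.4 equiv), THF/HMPA (3:1), rt
Reagents that add atoms: none
Why: Marshall propargylation: zerovalent palladium formed in the flask displaces the mesylate anti (SN2'), InI takes over the allenyl group, and the allenylindium adds to the aldehyde through a cyclic SE2' transition state, so the new C–C bond forms with net inversion and sets C6 as (R) with an anti C5 hydroxyl (5S); C4 is not touched and the C5 configuration is erased in step 9.

Step 6
Reactants: 13 [(E)-2-bromoethenyl]benzene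
Product: 14 [(1E)-but-1-en-3-yn-1-yl]benzene
Conditions: HC≡CMgBr, ZnBr2, THF, 0 °C; then 13, Pd(PPh3)4 (3 mol%), rt
Reagents that add atoms: ethynylmagnesium bromide C#C[Mg]Br
Why: Negishi alkynylation: ethynylzinc bromide couples with the alkenyl bromide at zerovalent palladium with retention of the E geometry; no stereocentre is formed.

Step 7
Reactants: 14 [(1E)-but-1-en-3-yn-1-yl]benzene
Product: 16 [(1E,3E)-3-ethyl-4-iodobuta-1,3-dien-1-yl]benzene, via dienylcopper 15 (not isolated)
Conditions: EtMgBr, CuBr·SMe2, Et2O/Me2S, −45 °C; then 14, −25 °C; then I2, THF, −78 to 0 °C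
Reagents that add atoms: ethylmagnesium bromide CC[Mg]Br; iodine II
Why: Normant carbocupration: ethylcopper adds syn across the terminal alkyne with copper on the terminal carbon, and iodinolysis of the C–Cu bond with retention gives the iodide in which ethyl and iodine are cis; no stereocentre is formed.

Step 8
Reactants: 12 tert-butyl (2E,4R,5S,6R)-2-ethyl-5-hydroxy-4,6-dimethyldec-2-en-7-ynoate; 16 [(1E,3E)-3-ethyl-4-iodobuta-1,3-dien-1-yl]benzene
Product: 18 tert-butyl (2E,4R,5R,6R,7E,9E,11E)-2,8,10-triethyl-5-hydroxy-4,6-dimethyl-12-phenyldodeca-2,7,9,11-tetraenoate, via alkenylzirconocene 17 (not isolated)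
Conditions: Cp2Zr(H)Cl (2.5 equiv), THF, 0 °C to rt; then 16, Pd(PPh3)4 (5 mol%), ZnCl2 (0.3 equiv), THF, rt
Reagents that add atoms: none
Why: Hydrozirconation adds H and Zr syn with zirconium on the less hindered, ethyl-bearing alkyne carbon (the first equivalent only forms the zirconium alkoxide), and the ZnCl2-assisted Negishi coupling proceeds with retention at both sp2 carbons to give the (7E,9E,11E)-triene; C4, C5 and C6 are untouched (the C5 descriptor changes from S to R only because the CIP priorities change).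

Step 9
Reactants: 18 tert-butyl (2E,4R,5R,6R,7E,9E,11E)-2,8,10-triethyl-5-hydroxy-4,6-dimethyl-12-phenyldodeca-2,7,9,11-tetraenoate
Product: 20 tert-butyl (1R,3R,3aS,4S,5R,7aS)-4,5,7-triethyl-1,3-dimethyl-2-oxo-5-[(E)-2-phenylethenyl]-2,3,3a,4,5,7a-hexahydro-1H-indene-4-carboxylate, via tetraenone 19 (not isolated)
Conditions: DMP (1.3 equiv), pyridine, CH2Cl2, 0 °C to rt; then PhMe, BHT, 80 °C
Reagents that add atoms: none
Why: Dess–Martin oxidation gives the ketone-tethered tetraene, which closes both rings in one intramolecular Diels–Alder reaction; allylic 1,3-strain places the C–H bond of each methyl-bearing centre (4R,6R) in the plane of the neighbouring ethyl-substituted alkene, so only one trans-fused transition state is unstrained, and suprafacial addition of the E,E-diene to the E-enoate sets C3a (S), C4 (S), C5 (R) and C7a (S).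

Step 10
Reactants: 20 tert-butyl (1R,3R,3aS,4S,5R,7aS)-4,5,7-triethyl-1,3-dimethyl-2-oxo-5-[(E)-2-phenylethenyl]-2,3,3a,4,5,7a-hexahydro-1H-indene-4-carboxylate
Product: 21 (1R,3R,3aS,4S,5R,7aS)-4,5,7-triethyl-1,3-dimethyl-2-oxo-5-[(E)-2-phenylethenyl]-2,3,3a,4,5,7a-hexahydro-1H-indene-4-carboxylic acid (norspiculoic acid A)
Conditions: TFA/CH2Cl2 (1:4), 0 °C
Reagents that add atoms: none
Why: Acidolysis of the tert-butyl ester by alkyl–oxygen cleavage (E1) releases isobutene without attack at the hindered carbonyl, and the two methyl-bearing centres next to the ketone already sit in the expected more stable arrangement (each methyl trans to the adjacent ring bond), so they are not at risk.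

## Compound list

1 | tert-butyl 2-bromobutanoate (racemic) | CCC(Br)C(=O)OC(C)(C)C | starting material
2 | triphenylphosphine | c1ccc(cc1)P(c1ccccc1)c1ccccc1 | starting material
3 | acrolein (prop-2-enal) | C=CC=O | starting material
4 | (1-tert-butoxy-1-oxobutan-2-yl)triphenylphosphonium bromide (racemic) | CCC(C(=O)OC(C)(C)C)[P+](c1ccccc1)(c1ccccc1)c1ccccc1.[Br-] | intermediate
5 | tert-butyl 2-(triphenyl-λ5-phosphanylidene)butanoate | CCC(C(=O)OC(C)(C)C)=P(c1ccccc1)(c1ccccc1)c1ccccc1 | intermediate
6 | tert-butyl (2E)-2-ethylpenta-2,4-dienoate | C=C/C=C(\CC)C(=O)OC(C)(C)C | intermediate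
7 | tert-butyl (2E,4R)-2-ethyl-4-methyl-5-oxopent-2-enoate | O=C[C@H](C)/C=C(\CC)C(=O)OC(C)(C)C | intermediate
8 | hex-3-yn-2-one | CCC#CC(C)=O | starting material
9 | (2S)-hex-3-yn-2-ol | CCC#C[C@H](C)O | intermediate
10 | (2S)-hex-3-yn-2-yl methanesulfonate | CCC#C[C@H](C)OS(C)(=O)=O | intermediate
11 | (aR)-(hexa-2,3-dien-4-yl)(iodo)indium methanesulfonate | CCC([In](I)OS(C)(=O)=O)=[C@@]=C([H])C | intermediate
12 | tert-butyl (2E,4R,5S,6R)-2-ethyl-5-hydroxy-4,6-dimethyldec-2-en-7-ynoate | CCC#C[C@@H](C)[C@@H](O)[C@H](C)/C=C(\CC)C(=O)OC(C)(C)C | intermediate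
13 | [(E)-2-bromoethenyl]benzene | Br/C=C/c1ccccc1 | starting material
14 | [(1E)-but-1-en-3-yn-1-yl]benzene | C#C/C=C/c1ccccc1 | intermediate
15 | [(1E,3E)-2-ethyl-4-phenylbuta-1,3-dien-1-yl]copper | [Cu]/C=C(CC)/C=C/c1ccccc1 | intermediate
16 | [(1E,3E)-3-ethyl-4-iodobuta-1,3-dien-1-yl]benzene | I/C=C(CC)/C=C/c1ccccc1 | intermediate
17 | tert-butyl (2E,4R,5S,6R,7E)-8-[chlorobis(cyclopentadienyl)zirconio]-5-{[chlorobis(cyclopentadienyl)zirconio]oxy}-2-ethyl-4,6-dimethyldeca-2,7-dienoate | CC/C([Zr](Cl)(C1C=CC=C1)C1C=CC=C1)=C\[C@@H](C)[C@@H](O[Zr](Cl)(C1C=CC=C1)C1C=CC=C1)[C@H](C)/C=C(\CC)C(=O)OC(C)(C)C | intermediate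
18 | tert-butyl (2E,4R,5R,6R,7E,9E,11E)-2,8,10-triethyl-5-hydroxy-4,6-dimethyl-12-phenyldodeca-2,7,9,11-tetraenoate | c1ccccc1/C=C/C(CC)=C/C(CC)=C/[C@@H](C)[C@@H](O)[C@H](C)/C=C(\CC)C(=O)OC(C)(C)C | intermediate
19 | tert-butyl (2E,4R,6R,7E,9E,11E)-2,8,10-triethyl-4,6-dimethyl-5-oxo-12-phenyldodeca-2,7,9,11-tetraenoate | c1ccccc1/C=C/C(CC)=C/C(CC)=C/[C@@H](C)C(=O)[C@H](C)/C=C(\CC)C(=O)OC(C)(C)C | intermediate
20 | tert-butyl (1R,3R,3aS,4S,5R,7aS)-4,5,7-triethyl-1,3-dimethyl-2-oxo-5-[(E)-2-phenylethenyl]-2,3,3a,4,5,7a-hexahydro-1H-indene-4-carboxylate | CCC1=C[C@](/C=C/c2ccccc2)(CC)[C@@](CC)(C(=O)OC(C)(C)C)[C@H]2[C@H]1[C@@H](C)C(=O)[C@@H]2C | intermediate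
21 | (1R,3R,3aS,4S,5R,7aS)-4,5,7-triethyl-1,3-dimethyl-2-oxo-5-[(E)-2-phenylethenyl]-2,3,3a,4,5,7a-hexahydro-1H-indene-4-carboxylic acid (norspiculoic acid A) | CCC1=C[C@](/C=C/c2ccccc2)(CC)[C@@](CC)(C(=O)O)[C@H]2[C@H]1[C@@H](C)C(=O)[C@@H]2C | target

## Step count and risks

Total step count: 10. Longest linear sequence: 6 (steps 1, 2, 5, 8, 9, 10).

**Step 2 (asymmetric hydroformylation).** The electron-poor dienoate may give the linear aldehyde, be hydrogenated, or give low ee, and 7 is prone to isomerise. The fallback takes C4 from the chiral pool instead of making it by catalysis; it sets out from 5 and comes back at 7. Commercial methyl (2S)-3-hydroxy-2-methylpropanoate is silylated (TBSCl, imidazole) to methyl (2S)-3-[(tert-butyldimethylsilyl)oxy]-2-methylpropanoate F1. Reduction with i-Bu2AlH at −78 °C gives (2S)-3-[(tert-butyldimethylsilyl)oxy]-2-methylpropanal F2. Its Wittig reaction with ylide 5 (made as in step 1) gives tert-butyl (2E,4R)-5-[(tert-butyldimethylsilyl)oxy]-2-ethyl-4-methylpent-2-enoate F3. HF·pyridine frees tert-butyl (2E,4R)-2-ethyl-5-hydroxy-4-methylpent-2-enoate F4, and Dess–Martin oxidation of F4 gives 7, used at once in step 5.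

**Step 8 (hydrozirconation and Negishi coupling).** The zirconium alkoxide may steer zirconium to the wrong alkyne carbon, and the hydride may touch the enoate. The fallback replaces hydrometalation by carbopalladation; it sets out from 12 and 16 and comes back at 18. A formate-mediated reductive Heck reaction (Pd(OAc)2, PPh3, HCO2H, Et3N, DMF, 40 °C) lets the dienylpalladium iodide add syn across the alkyne with the dienyl group on the less hindered, ethyl-bearing carbon. Formate then replaces palladium by hydrogen with retention, giving 18 directly without any metal hydride reagent.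

**Step 9 (oxidation and double ring closure).** The β,γ-unsaturated ketone 19 may slip into conjugation or epimerise before it cyclises. The fallback reverses the order of cyclisation and oxidation; it sets out from 18 and comes back at 20. The tetraenol 18, which has no enolisable centre, is heated (PhMe, BHT, 110 °C) so that the same intramolecular Diels–Alder reaction gives tert-butyl (1R,2R,3R,3aS,4S,5R,7aS)-4,5,7-triethyl-2-hydroxy-1,3-dimethyl-5-[(E)-2-phenylethenyl]-2,3,3a,4,5,7a-hexahydro-1H-indene-4-carboxylate F5. Dess–Martin oxidation of F5 then gives 20.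

Further compounds
F1 | step 2 | methyl (2S)-3-[(tert-butyldimethylsilyl)oxy]-2-methylpropanoate | CC(C)(C)[Si](C)(C)OC[C@H](C)C(=O)OC
F2 | step 2 | (2S)-3-[(tert-butyldimethylsilyl)oxy]-2-methylpropanal | CC(C)(C)[Si](C)(C)OC[C@H](C)C=O
F3 | step 2 | tert-butyl (2E,4R)-5-[(tert-butyldimethylsilyl)oxy]-2-ethyl-4-methylpent-2-enoate | CC(C)(C)[Si](C)(C)OC[C@H](C)/C=C(\CC)C(=O)OC(C)(C)C
F4 | step 2 | tert-butyl (2E,4R)-2-ethyl-5-hydroxy-4-methylpent-2-enoate | OC[C@H](C)/C=C(\CC)C(=O)OC(C)(C)C
F0 | step 8 | none | none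
F5 | step 9 | tert-butyl (1R,2R,3R,3aS,4S,5R,7aS)-4,5,7-triethyl-2-hydroxy-1,3-dimethyl-5-[(E)-2-phenylethenyl]-2,3,3a,4,5,7a-hexahydro-1H-indene-4-carboxylate | CCC1=C[C@](/C=C/c2ccccc2)(CC)[C@@](CC)(C(=O)OC(C)(C)C)[C@H]2[C@H]1[C@@H](C)[C@@H](O)[C@@H]2C
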